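**Remark (assumption):** the target SMILES contains no stereocentre and no stereogenic double bond, so the compound is achiral and "single enantiomer" is taken to mean the compound as drawn. Compounds 1 and 10 are taken to be commercial.

**Locants:** explanations use chromone locants (O1, C2–C8a) and primed locants (C1′–C6′) for the benzene ring of the benzofuran. Names use 11H-benzofuro[2,3-b]chromen-11-one numbering: C1 = C5, C2 = C6, C3 = C7, C4 = C8, C5a = C2, C7 = C3′, C8 = C4′, C9 = C5′, C10b = C3, C11 = C4.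

## Plan

1. Retrosynthesis: the pyran ring is cut first at O–CMe2 and at C8–CH=, back to the aryl 1,1-dimethylpropargyl ether 21. The 5′-OH is then traced to a formyl group (Dakin) and the 7-OH to a MOM ether.
2. Next the furan C2–O bond and the C3–C1′ bond are cut, giving 3-iodo-2-(methylsulfanyl)chromone 9 and ortho-hydroxyaryl boronate 15. The ring-B prenyl group is cut by a retro-Claisen to an ether of 5-bromo-2,4-dihydroxybenzaldehyde, and the pyranone is cut to ketone 4, made from the symmetric phenol 3.
3. Forward: ring A is bought (1) and converted into phenol 3; the pyranone closes in step 3; ring B is bought (10) and prenylated in steps 7–9; the furan closes in step 11; the pyran closes last, in step 15.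
4. Enabling feature: ring A is fully substituted, and the pyran oxygen on C7 has C6 (methyl) and C8 as its ortho carbons. In 21 the only ring-A C–H is C8 (between C7–O and C8a–O1), so an O-to-C sigmatropic shift can only end there, and the resulting 8-alkenyl-7-oxo array is a 1-oxatriene set up for 6π closure.
5. Stereochemistry: none to set; only regiochemistry is controlled, through the symmetry of 3, blocked ortho positions and hydrogen-bonded phenols.

Key step: step 15

## Route

Step 1
Reactants: 1 2,6-dimethoxytoluene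
Product: 3 3,5-dimethoxy-4-methylphenol, via aryl pinacol boronate 2 (not isolated)
Conditions: [Ir(OMe)(cod)]2 (1.5 mol%), dtbpy (3 mol%), B2pin2 (1.0 equiv), THF, 80 °C; then Oxone, acetone/H2O, rt
Reagents that add atoms: bis(pinacolato)diboron, CC1(C)OB(OC1(C)C)B1OC(C)(C)C(C)(C)O1 (boron of 2); Oxone (potassium peroxymonosulfate), [K+].[O-]S(=O)(=O)OO (oxygen of 3)
Why: Sterically controlled iridium-catalysed C–H borylation should occur only at C4 of 1, the one C–H without an ortho substituent, and oxidation of the C–B bond in the same flask should give the symmetric phenol 3, whose two ortho positions are equivalent (C–H borylation/oxidation).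

Step 2
Reactants: 3 3,5-dimethoxy-4-methylphenol
Product: 4 1-(6-hydroxy-2,4-dimethoxy-3-methylphenyl)ethan-1-one
Conditions: AcOH, BF3·OEt2 (3 equiv), 90 °C; aq. NaOAc work-up
Reagents that add atoms: acetic acid, CC(=O)O
Why: Friedel–Crafts C-acylation ortho to the phenol (para is blocked by methyl, and the two ortho sites are identical) should give a single ketone whose free OH lies next to an aromatic CH and whose ortho-OMe lies next to the ring methyl, which fixes the later 5-O/6-Me/7-O/8-H pattern; the boron chelate is cleaved on aqueous work-up.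

Step 3
Reactants: 4 1-(6-hydroxy-2,4-dimethoxy-3-methylphenyl)ethan-1-one
Product: 6 5,7-dimethoxy-6-methyl-2-(methylsulfanyl)-4H-chromen-4-one, via ketene dithioacetal 5 (not isolated)
Conditions: t-BuOK (3.1 equiv), CS2, THF, 0 °C; MeI (2.2 equiv), 0 °C to rt; then 60 °C
Reagents that add atoms: carbon disulfide, S=C=S; iodomethane, CI
Why: Deprotonation of the methyl ketone, addition to CS2 and double S-methylation should give ketene dithioacetal 5, whose ortho-phenoxide closes the pyranone by intramolecular addition–elimination with loss of methanethiolate (α-oxoketene dithioacetal route to 2-alkylthiochromones).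

Step 4
Reactants: 6 5,7-dimethoxy-6-methyl-2-(methylsulfanyl)-4H-chromen-4-one
Product: 7 3-iodo-5,7-dimethoxy-6-methyl-2-(methylsulfanyl)-4H-chromen-4-one
Conditions: LDA (1.2 equiv), THF, −78 °C; I2, −78 to 0 °C
Reagents that add atoms: iodine, II
Why: LDA should remove the only vinylic proton, C3–H, which is acidified by the adjacent carbonyl and the β-sulfur, and the iodine quench places the halogen at C3 without touching the electron-rich C8–H that an electrophilic iodination would attack (directed deprotonation/iodination of a 2-substituted chromone).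

Step 5
Reactants: 7 3-iodo-5,7-dimethoxy-6-methyl-2-(methylsulfanyl)-4H-chromen-4-one
Product: 8 5,7-dihydroxy-3-iodo-6-methyl-2-(methylsulfanyl)-4H-chromen-4-one
Conditions: BBr3 (4 equiv), CH2Cl2, −78 °C to rt; H2O quench
Reagents that add atoms: none
Why: BBr3 should cleave both aryl methyl ethers (the 5-OMe through the C4=O chelate, the 7-OMe on warming) while the S-methyl group and the vinylic iodide stay intact, and the step is placed here because no acid-sensitive group is present yet (Lewis acid ether cleavage).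

Step 6
Reactants: 8 5,7-dihydroxy-3-iodo-6-methyl-2-(methylsulfanyl)-4H-chromen-4-one
Product: 9 5-hydroxy-3-iodo-7-(methoxymethoxy)-6-methyl-2-(methylsulfanyl)-4H-chromen-4-one
Conditions: MOMCl (1.1 equiv), i-Pr2NEt, CH2Cl2, 0 °C
Reagents that add atoms: chloromethyl methyl ether, COCCl
Why: The 5-OH is held in a hydrogen bond to C4=O, so one equivalent of MOMCl should etherify only the acidic 7-OH, which keeps ring A from becoming a deactivating phenoxide during the base-mediated union (selective O-alkylation).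

Step 7
Reactants: 10 5-bromo-2,4-dihydroxybenzaldehyde
Product: 11 5-bromo-2-hydroxy-4-[(2-methylbut-3-yn-2-yl)oxy]benzaldehyde
Conditions: 3-chloro-3-methylbut-1-yne (1.3 equiv), DBU (1.2 equiv), CuCl2·2H2O (1 mol%), MeCN, 0 °C to rt
Reagents that add atoms: 3-chloro-3-methylbut-1-yne, C#CC(C)(C)Cl
Why: The 4-OH (para to CHO, not chelated, more acidic) should be alkylated in preference to the 2-OH, which is hydrogen-bonded to the aldehyde (copper-catalysed tertiary propargylic etherification of a phenol).

Step 8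
Reactants: 11 5-bromo-2-hydroxy-4-[(2-methylbut-3-yn-2-yl)oxy]benzaldehyde
Product: 12 5-bromo-2-hydroxy-4-[(2-methylbut-3-en-2-yl)oxy]benzaldehyde
Conditions: H2 (1 atm), Lindlar catalyst, quinoline, EtOAc, rt
Reagents that add atoms: none
Why: Semihydrogenation over the poisoned catalyst should stop at the terminal alkene and leave the C–Br bond and the aldehyde untouched (Lindlar reduction).

Step 9
Reactants: 12 5-bromo-2-hydroxy-4-[(2-methylbut-3-en-2-yl)oxy]benzaldehyde
Product: 14 5-bromo-2,4-dihydroxy-3-(3-methylbut-2-en-1-yl)benzaldehyde, via Claisen dienone 13 (not isolated)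
Conditions: PhNEt2, 130 °C, Ar
Reagents that add atoms: none
Why: The aromatic Claisen rearrangement of the 1,1-dimethylallyl ether should deliver a normal prenyl group to C3, the only free ortho position of that oxygen (the other ortho carbon carries bromine), and tautomerisation of dienone 13 restores the phenol ([3,3]-sigmatropic rearrangement).

Step 10
Reactants: 14 5-bromo-2,4-dihydroxy-3-(3-methylbut-2-en-1-yl)benzaldehyde
Product: 15 2,4-dihydroxy-3-(3-methylbut-2-en-1-yl)-5-(4,4,5,5-tetramethyl-1,3,2-dioxaborolan-2-yl)benzaldehyde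
Conditions: B2pin2 (1.2 equiv), PdCl2(dppf) (5 mol%), KOAc, 1,4-dioxane, 85 °C
Reagents that add atoms: bis(pinacolato)diboron, CC1(C)OB(OC1(C)C)B1OC(C)(C)C(C)(C)O1
Why: With the weak base KOAc the C–Br bond should be converted into C–Bpin in the presence of the aldehyde, the phenols and the trisubstituted alkene (Miyaura borylation).

Step 11
Reactants: 9 5-hydroxy-3-iodo-7-(methoxymethoxy)-6-methyl-2-(methylsulfanyl)-4H-chromen-4-one; 15 2,4-dihydroxy-3-(3-methylbut-2-en-1-yl)-5-(4,4,5,5-tetramethyl-1,3,2-dioxaborolan-2-yl)benzaldehyde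
Product: 17 1,8-dihydroxy-3-(methoxymethoxy)-2-methyl-7-(3-methylbut-2-en-1-yl)-11-oxo-11H-benzofuro[2,3-b]chromene-9-carbaldehyde, via 2-(methylsulfanyl)isoflavone 16 (not isolated)
Conditions: Pd(OAc)2 (5 mol%), SPhos (10 mol%), K3PO4 (3 equiv), 1,4-dioxane/H2O (10:1), 60 °C then 95 °C, Ar
Reagents that add atoms: none
Why: Oxidative addition should occur at the C3–I bond (the C–S bond is inert without copper), Suzuki–Miyaura coupling places the free 2′-OH of 16 next to C2, and the phenoxide should close the furan ring by addition–elimination with loss of methanethiolate, since only the OH ortho to the new aryl–C3 bond can reach C2 (cross-coupling followed by intramolecular vinylic substitution).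

Step 12
Reactants: 17 1,8-dihydroxy-3-(methoxymethoxy)-2-methyl-7-(3-methylbut-2-en-1-yl)-11-oxo-11H-benzofuro[2,3-b]chromene-9-carbaldehyde
Product: 18 1,3,8-trihydroxy-2-methyl-7-(3-methylbut-2-en-1-yl)-11-oxo-11H-benzofuro[2,3-b]chromene-9-carbaldehyde
Conditions: HCl (1.25 M in MeOH), THF, 40 °C
Reagents that add atoms: none
Why: The MOM acetal of the vinylogous-acid 7-OH should be cleaved by dilute methanolic HCl under conditions too mild to cyclise the prenyl group onto the 4′-OH, which is in addition tied up in a hydrogen bond to the 5′-CHO (acetal cleavage).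

Step 13
Reactants: 18 1,3,8-trihydroxy-2-methyl-7-(3-methylbut-2-en-1-yl)-11-oxo-11H-benzofuro[2,3-b]chromene-9-carbaldehyde
Product: 19 1,8-dihydroxy-2-methyl-3-[(2-methylbut-3-yn-2-yl)oxy]-7-(3-methylbut-2-en-1-yl)-11-oxo-11H-benzofuro[2,3-b]chromene-9-carbaldehyde
Conditions: 3-chloro-3-methylbut-1-yne (1.3 equiv), DBU (1.1 equiv), CuCl2·2H2O (2 mol%), MeCN/DMF, 0 °C to rt
Reagents that add atoms: 3-chloro-3-methylbut-1-yne, C#CC(C)(C)Cl
Why: Of the three phenols only the 7-OH is not hydrogen-bonded to a carbonyl (5-OH to C4=O, 4′-OH to the 5′-CHO) and it is the most acidic, so one equivalent of base should give the mono(1,1-dimethylpropargyl) ether (copper-catalysed propargylic etherification).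

Step 14
Reactants: 19 1,8-dihydroxy-2-methyl-3-[(2-methylbut-3-yn-2-yl)oxy]-7-(3-methylbut-2-en-1-yl)-11-oxo-11H-benzofuro[2,3-b]chromene-9-carbaldehyde
Product: 21 1,8,9-trihydroxy-2-methyl-3-[(2-methylbut-3-yn-2-yl)oxy]-7-(3-methylbut-2-en-1-yl)-11H-benzofuro[2,3-b]chromen-11-one, via aryl formate 20 (not isolated)
Conditions: 30% H2O2 (1.5 equiv), Na2CO3, THF/H2O, 0 °C, Ar; Na2S2O3, then pH 4
Reagents that add atoms: hydrogen peroxide, OO
Why: In the Dakin reaction hydroperoxide adds to the ortho-hydroxy aldehyde, aryl migration gives formate 20 and hydrolysis releases the catechol, while the alkene, the alkyne and the ethers are inert to nucleophilic peroxide and carbonate at 0 °C under argon limits attack at C2 and air oxidation of the catechol.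

Step 15
Reactants: 21 1,8,9-trihydroxy-2-methyl-3-[(2-methylbut-3-yn-2-yl)oxy]-7-(3-methylbut-2-en-1-yl)-11H-benzofuro[2,3-b]chromen-11-one
Product: 25 triquetrumone A, via allenyl dienone 22 (not isolated), via allenyl phenol 23 (not isolated), via ortho-quinone methide 24 (not isolated)
Conditions: PhNEt2 (degassed), 180 °C, Ar
Reagents that add atoms: none
Why: Heating should trigger an aromatic propargyl Claisen [3,3] shift from O7 to C8 to give allenyl dienone 22, which enolises to allenyl phenol 23; a 1,5-hydrogen shift from the 7-OH to the central allene carbon then gives the Z ortho-quinone methide 24, and an oxa-6π electrocyclisation forms the O–CMe2 bond and restores the aromatic ring. The closest known reaction type is the thermal conversion of aryl 1,1-dimethylpropargyl ethers into 2,2-dimethyl-2H-chromenes. The pyran ring closes by a disrotatory 6π electrocyclisation of the 1-oxatriene O=C7–C8=CH–CH=CMe2, a six-membered closure at the sp2 CMe2 terminus. No stereocentre is created, so no stereocontrol is needed. The step needs regioselectivity for C8 over C6 and tolerance of the prenyl group and the free catechol: C6 carries the methyl group, so a shift there would give a dienone that cannot enolise and can only revert, the para position C4a is quaternary, and neutral, oxygen-free, amine-buffered conditions should leave the trisubstituted alkene and the catechol untouched. The gem-dimethyl group should speed both the [3,3] step and the ring closure.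

## Compound list

1 | 2,6-dimethoxytoluene | COc1cccc(OC)c1C | starting material
2 | 2-(3,5-dimethoxy-4-methylphenyl)-4,4,5,5-tetramethyl-1,3,2-dioxaborolane | COc1cc(B2OC(C)(C)C(C)(C)O2)cc(OC)c1C | intermediate
3 | 3,5-dimethoxy-4-methylphenol | COc1cc(O)cc(OC)c1C | intermediate
4 | 1-(6-hydroxy-2,4-dimethoxy-3-methylphenyl)ethan-1-one | CC(=O)c1c(O)cc(OC)c(C)c1OC | intermediate
5 | 1-(6-hydroxy-2,4-dimethoxy-3-methylphenyl)-3,3-bis(methylsulfanyl)prop-2-en-1-one | CSC(SC)=CC(=O)c1c(O)cc(OC)c(C)c1OC | intermediate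
6 | 5,7-dimethoxy-6-methyl-2-(methylsulfanyl)-4H-chromen-4-one | CSc1cc(=O)c2c(OC)c(C)c(OC)cc2o1 | intermediate
7 | 3-iodo-5,7-dimethoxy-6-methyl-2-(methylsulfanyl)-4H-chromen-4-one | CSc1oc2cc(OC)c(C)c(OC)c2c(=O)c1I | intermediate
8 | 5,7-dihydroxy-3-iodo-6-methyl-2-(methylsulfanyl)-4H-chromen-4-one | CSc1oc2cc(O)c(C)c(O)c2c(=O)c1I | intermediate
9 | 5-hydroxy-3-iodo-7-(methoxymethoxy)-6-methyl-2-(methylsulfanyl)-4H-chromen-4-one | CSc1oc2cc(OCOC)c(C)c(O)c2c(=O)c1I | intermediate
10 | 5-bromo-2,4-dihydroxybenzaldehyde | O=Cc1cc(Br)c(O)cc1O | starting material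
11 | 5-bromo-2-hydroxy-4-[(2-methylbut-3-yn-2-yl)oxy]benzaldehyde | O=Cc1cc(Br)c(OC(C)(C)C#C)cc1O | intermediate
12 | 5-bromo-2-hydroxy-4-[(2-methylbut-3-en-2-yl)oxy]benzaldehyde | O=Cc1cc(Br)c(OC(C)(C)C=C)cc1O | intermediate
13 | 5-bromo-2-hydroxy-3-(3-methylbut-2-en-1-yl)-4-oxocyclohexa-1,5-diene-1-carbaldehyde (racemic, transient) | O=CC1=C(O)C(CC=C(C)C)C(=O)C(Br)=C1 | intermediate
14 | 5-bromo-2,4-dihydroxy-3-(3-methylbut-2-en-1-yl)benzaldehyde | O=Cc1cc(Br)c(O)c(CC=C(C)C)c1O | intermediate
15 | 2,4-dihydroxy-3-(3-methylbut-2-en-1-yl)-5-(4,4,5,5-tetramethyl-1,3,2-dioxaborolan-2-yl)benzaldehyde | O=Cc1cc(B2OC(C)(C)C(C)(C)O2)c(O)c(CC=C(C)C)c1O | intermediate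
16 | 2,4-dihydroxy-5-[5-hydroxy-7-(methoxymethoxy)-6-methyl-2-(methylsulfanyl)-4-oxo-4H-chromen-3-yl]-3-(3-methylbut-2-en-1-yl)benzaldehyde | CC(C)=CCc1c(O)c(C=O)cc(c1O)-c1c(SC)oc2cc(OCOC)c(C)c(O)c2c1=O | intermediate
17 | 1,8-dihydroxy-3-(methoxymethoxy)-2-methyl-7-(3-methylbut-2-en-1-yl)-11-oxo-11H-benzofuro[2,3-b]chromene-9-carbaldehyde | CC(C)=CCc1c(O)c(C=O)cc2c1oc1oc3cc(OCOC)c(C)c(O)c3c(=O)c12 | intermediate
18 | 1,3,8-trihydroxy-2-methyl-7-(3-methylbut-2-en-1-yl)-11-oxo-11H-benzofuro[2,3-b]chromene-9-carbaldehyde | CC(C)=CCc1c(O)c(C=O)cc2c1oc1oc3cc(O)c(C)c(O)c3c(=O)c12 | intermediate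
19 | 1,8-dihydroxy-2-methyl-3-[(2-methylbut-3-yn-2-yl)oxy]-7-(3-methylbut-2-en-1-yl)-11-oxo-11H-benzofuro[2,3-b]chromene-9-carbaldehyde | CC(C)=CCc1c(O)c(C=O)cc2c1oc1oc3cc(OC(C)(C)C#C)c(C)c(O)c3c(=O)c12 | intermediate
20 | 1,8-dihydroxy-2-methyl-3-[(2-methylbut-3-yn-2-yl)oxy]-7-(3-methylbut-2-en-1-yl)-11-oxo-11H-benzofuro[2,3-b]chromen-9-yl formate | CC(C)=CCc1c(O)c(OC=O)cc2c1oc1oc3cc(OC(C)(C)C#C)c(C)c(O)c3c(=O)c12 | intermediate
21 | 1,8,9-trihydroxy-2-methyl-3-[(2-methylbut-3-yn-2-yl)oxy]-7-(3-methylbut-2-en-1-yl)-11H-benzofuro[2,3-b]chromen-11-one | CC(C)=CCc1c(O)c(O)cc2c1oc1oc3cc(OC(C)(C)C#C)c(C)c(O)c3c(=O)c12 | intermediate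
22 | 1,8,9-trihydroxy-2-methyl-4-(3-methylbuta-1,2-dien-1-yl)-7-(3-methylbut-2-en-1-yl)-4H-benzofuro[2,3-b]chromene-3,11-dione (racemic, transient) | CC(C)=CCC1=C(O)C(O)=CC2=C1OC3=C2C(=O)C4=C(O3)C(C=C=C(C)C)C(=O)C(C)=C4O | intermediate
23 | 1,3,8,9-tetrahydroxy-2-methyl-4-(3-methylbuta-1,2-dien-1-yl)-7-(3-methylbut-2-en-1-yl)-11H-benzofuro[2,3-b]chromen-11-one | CC(C)=CCc1c(O)c(O)cc2c1oc1oc3c(C=C=C(C)C)c(O)c(C)c(O)c3c(=O)c12 | intermediate
24 | (4Z)-1,8,9-trihydroxy-2-methyl-4-(3-methylbut-2-en-1-ylidene)-7-(3-methylbut-2-en-1-yl)-4H-benzofuro[2,3-b]chromene-3,11-dione | CC(C)=CCC1=C(O)C(O)=CC2=C1OC3=C2C(=O)C4=C(O3)/C(=C/C=C(C)C)C(=O)C(C)=C4O | intermediate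
25 | triquetrumone A (compound 21 skeleton with a 2,2-dimethyl-2H-pyran fused across O7 and C8; 5-OH, 6-Me, 3′-prenyl, 4′,5′-dihydroxy) | CC(C)=CCc1c(O)c(O)cc2c1oc1oc3c4c(c(C)c(O)c3c(=O)c12)OC(C)(C)C=C4 | target

## Count and risks

Total step count: 15. Longest linear sequence: 11 steps (steps 1–6 and 11–15, from 1); the ring-B branch (steps 7–10, from 10) joins at step 11.

**Step 11 (most likely to fail).** The methanethiolate released by ring closure may deactivate the palladium catalyst while coupling is still running, the electron-rich ortho-hydroxyaryl boronate may protodeboronate, and aqueous base may hydrolyse the C2–SMe group before the furan closes. The fallback separates coupling from ring closure by masking the phenols. It sets out from 14: both phenols are etherified (MOMCl, NaH, DMF) to give 5-bromo-2,4-bis(methoxymethoxy)-3-(3-methylbut-2-en-1-yl)benzaldehyde F1, and Miyaura borylation gives 2,4-bis(methoxymethoxy)-3-(3-methylbut-2-en-1-yl)-5-(4,4,5,5-tetramethyl-1,3,2-dioxaborolan-2-yl)benzaldehyde F2. Suzuki coupling of F2 with 9 should give the open tris-MOM 2-(methylsulfanyl)isoflavone F3, with no thiolate released during catalysis. Methanolic HCl then removes the three MOM groups to give the triol 2-(methylsulfanyl)isoflavone F4, and K2CO3 in DMF at 60 °C closes the furan ring by vinylic substitution. This gives 18, so the route is rejoined at 18 and step 12 is not needed.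

**Step 10.** The bromide may be reduced instead of borylated, palladium phenoxide formation may stall the catalyst, and the free ortho-hydroxy boronate may be lost on isolation. The fallback uses no boron reagent and forms the C–O bond before the C–C bond. It sets out from 6, with 14 as partner: BBr3 gives 5,7-dihydroxy-6-methyl-2-(methylsulfanyl)-4H-chromen-4-one F5, MOMCl/i-Pr2NEt gives the 7-MOM ether 5-hydroxy-7-(methoxymethoxy)-6-methyl-2-(methylsulfanyl)-4H-chromen-4-one F6, and mCPBA gives the sulfone 5-hydroxy-7-(methoxymethoxy)-6-methyl-2-(methylsulfonyl)-4H-chromen-4-one F7. The non-chelated 4-phenoxide of 14 (K2CO3, DMF) then displaces methanesulfinate from C2 to give the 2-aryloxychromone 5-bromo-2-hydroxy-4-{[5-hydroxy-7-(methoxymethoxy)-6-methyl-4-oxo-4H-chromen-2-yl]oxy}-3-(3-methylbut-2-en-1-yl)benzaldehyde F8. Intramolecular palladium-catalysed direct arylation of C3–H (Pd(OAc)2, PCy3·HBF4, K2CO3, DMA, 110 °C) closes the furan ring and gives 17, where the route is rejoined; compounds 7–9 and 15 are then not needed.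

**Step 4.** Metalation may compete at C8 (between O1 and the 7-OMe) or at the S-methyl group, or the amide base may attack C2. The fallback makes the C3–I bond while the pyranone ring is formed. It sets out from 5, isolated by running step 3 without the final heating. Iodine (I2, NaHCO3, MeCN, rt) should add to the nucleophilic α-carbon of the ketene dithioacetal, the phenol closes onto the resulting dithiocarbenium ion, and loss of methanethiol gives 7 directly, where the route is rejoined (no new compound, F0).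

## Further compounds

F1 | step 11 | 5-bromo-2,4-bis(methoxymethoxy)-3-(3-methylbut-2-en-1-yl)benzaldehyde | O=Cc1cc(Br)c(OCOC)c(CC=C(C)C)c1OCOC
F2 | step 11 | 2,4-bis(methoxymethoxy)-3-(3-methylbut-2-en-1-yl)-5-(4,4,5,5-tetramethyl-1,3,2-dioxaborolan-2-yl)benzaldehyde | O=Cc1cc(B2OC(C)(C)C(C)(C)O2)c(OCOC)c(CC=C(C)C)c1OCOC
F3 | step 11 | 5-[5-hydroxy-7-(methoxymethoxy)-6-methyl-2-(methylsulfanyl)-4-oxo-4H-chromen-3-yl]-2,4-bis(methoxymethoxy)-3-(3-methylbut-2-en-1-yl)benzaldehyde | CC(C)=CCc1c(OCOC)c(C=O)cc(c1OCOC)-c1c(SC)oc2cc(OCOC)c(C)c(O)c2c1=O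
F4 | step 11 | 5-[5,7-dihydroxy-6-methyl-2-(methylsulfanyl)-4-oxo-4H-chromen-3-yl]-2,4-dihydroxy-3-(3-methylbut-2-en-1-yl)benzaldehyde | CC(C)=CCc1c(O)c(C=O)cc(c1O)-c1c(SC)oc2cc(O)c(C)c(O)c2c1=O
F5 | step 10 | 5,7-dihydroxy-6-methyl-2-(methylsulfanyl)-4H-chromen-4-one | CSc1cc(=O)c2c(O)c(C)c(O)cc2o1
F6 | step 10 | 5-hydroxy-7-(methoxymethoxy)-6-methyl-2-(methylsulfanyl)-4H-chromen-4-one | CSc1cc(=O)c2c(O)c(C)c(OCOC)cc2o1
F7 | step 10 | 5-hydroxy-7-(methoxymethoxy)-6-methyl-2-(methylsulfonyl)-4H-chromen-4-one | CS(=O)(=O)c1cc(=O)c2c(O)c(C)c(OCOC)cc2o1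
F8 | step 10 | 5-bromo-2-hydroxy-4-{[5-hydroxy-7-(methoxymethoxy)-6-methyl-4-oxo-4H-chromen-2-yl]oxy}-3-(3-methylbut-2-en-1-yl)benzaldehyde | O=Cc1cc(Br)c(Oc2cc(=O)c3c(O)c(C)c(OCOC)cc3o2)c(CC=C(C)C)c1O
F0 | step 4 | none | none
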